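Readings and results were generated by integration on assumed constants; noise was put on by code.

An easy step comes first: in the red and violet runs, side product A and target together already stand at 99.4% and 99.6% of the substrate charged at the first reading and then hold nearly level, so these runs give us the split but no clock.

| setting | red | violet | flask |
|---|---|---|---|
| substrate | 0.36 M | 0.36 M | 0.36 M |
| coupling partner | 0.17 M | 0.68 M | 0.342 M |
| remark | run made earlier | run made earlier |  |
| time |  |  | 40 min |

- red (time / min: side product A / %, target / %): 1.33: 70.8, 28.6; 4.00: 70.4, 29.0; 6.00: 68.8, 32.1; 10.0: 71.5, 29.8; 15.0: 69.8, 29.0; 20.0: 70.7, 28.2; 25.0: 70.6, 27.3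
- violet (time / min: side product A / %, target / %): 2.00: 31.5, 68.1; 3.00: 30.2, 67.5; 4.00: 32.2, 68.6; 6.00: 32.3, 68.8; 10.0: 32.4, 69.9; 15.0: 31.7, 69.1; 25.0: 28.0, 68.0

(standard deviation of a reading: 1 percentage point)

- share of side product A in side product A plus target at 1.2 s
- share of side product A in side product A plus target at 40 min



We let substrate go to side product A at first order, in competition with substrate plus coupling partner going to target, so that d[target]/d[side product A] = [coupling partner]/κ and [coupling partner] falls as its start value times exp(−[side product A]/κ). The red means, 70.4% side product A and 29.1% target, read κ as 0.264 M. The violet means, 31.2% and 68.6%, read it as 0.249 M.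

We carry their mean, κ = 0.256 M, the [coupling partner] at which both routes run equally fast, a selectivity factor. One Newton step from an even split, with the substrate used up, gives our flask share of 51.3% at the end. By the same reckoning the flask's share begins at κ/(κ+[coupling partner]) = 42.8%, which is lower, so we place its share at 1.2 s between the two.

The forecast gives 46% (42% to 51.5%) at 1.2 s and 51.5% (49% to 54%) at 40 min, slightly above our end share, on the ground that “Only the final selectivity is therefore informative, not the rate.”

The flask gives 45.1% and 50.6%, both inside those ranges.

    substrate + intermediate → side product B (k = 0.0147 L mol⁻¹ s⁻¹)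
    substrate → side product A (k = 0.200 s⁻¹)
    substrate + coupling partner → target (k = 0.818 L mol⁻¹ s⁻¹)
    substrate + coupling partner ⇌ intermediate (K = 2.20 L mol⁻¹, k = 0.0294 L mol⁻¹ s⁻¹)

Entered into the same relation with κ, the flask's share of 50.6% leaves 49.1% of the coupling partner, and the flask holds 48.0% of its charge at 40.0 min, with substrate at 0%. For the neighbouring flask with 0.21 M of coupling partner, the same Newton step gives a share of 64.6%. That neighbouring flask ends at 64.7% side product A in the sum, with target at 35.3% of the substrate charged.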